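## Structural features

The target is a depsidone. Ring A and ring B are joined twice: by an aryl ester (ring A carboxyl to the ring B oxygen para to the lactone carbonyl) and by a diaryl ether between the two neighbouring carbons, which closes a seven-membered dibenzo[b,e][1,4]dioxepin-11-one. On ring A the ester carbon is flanked by the ether oxygen and by the 2-oxoheptyl chain, and a methoxy group sits para to it, so the two ring A oxygens are meta with one C–H between them. Ring B has a single hydrogen and is fused to an isochroman-1-one whose C3 is a spiroketal carbon shared with a 6-methyloxane. The two stereocentres, the spiro carbon (S) and the methyl-bearing carbon (R), sit on either side of the oxane oxygen. With methyl and arylmethyl equatorial and the lactone oxygen axial, the spiro centre is the anomerically favoured epimer and can follow from the carbinol centre by equilibration. Fragile groups are the aryl ester of the central ring, the acyloxy ketal, and the benzylic ketone, whose oxygen lies six atoms from the ring A ester carbon and can close an isocoumarin. The real difficulty is the diaryl ether between two fully flanked carbons, and the order in which ester, ketone and phenols are unveiled. The key step uses the ring A sequence C(OAr)–CH–C(OMe)–CH–C(CH2R)–C(CO2R): one ketene carbon, the two carbons of methoxyethyne and a vinyl unit carrying chain and ester map onto it atom for atom.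

## Logic of the disconnections

25 to 24: the ester C–O bond of the seven-membered ring is cut first. It is the most easily cleaved bond of 25, and closing it last means no later step can open it. The cut gives an open diaryl ether seco acid. The forward step must steer the activated carboxyl to the ring B hydroxyl beside the ether bridge and not to the side-chain ketone; the other ring B hydroxyl is para to the bridge, hydrogen-bonded to the lactone carbonyl, and cannot reach.

24 to 23: three O–CH2Ph bonds (one ester, two ethers) are cut together. One neutral hydrogenolysis then frees everything, with no base or nucleophile near the acyloxy ketal. This demands that nothing else reducible is present, so the alkyne must already be the ketone and the bromine already spent.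

23 to 22: the side-chain C=O is traced back to the internal alkyne, cutting the C–O bond on the carbon next to the benzylic CH2. A benzylic ketone beside an ester would enolise and condense in the basic ether coupling, whereas the alkyne is inert, so no ketone protection is needed. The forward step must hydrate one alkyne carbon only, which calls for participation of the neighbouring ester carbonyl through a six-membered ring.

22 to 15 and 21: the ring B C–O bond of the diaryl ether is cut. This is the most convergent split, into two halves of similar size. It demands a copper coupling of a chelated, weakly nucleophilic phenol with a doubly ortho-substituted, electron-rich bromide, under a base that leaves the propargylic CH2 alone.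

15 to 8 and 11: three ring A C–C bonds are cut: hydroxyl-bearing carbon to the ring CH between the oxygens, methoxy-bearing carbon to the other ring CH, and hydroxyl-bearing carbon to the ester-bearing carbon. Every ring A substituent is then placed by the connectivity of two acyclic partners. The demand is an E enoate, an excess of the volatile ynol ether, and light that spares the ester. The carboxyl of 8 and 15 is carried as a benzyl ester: a hindered simple alkyl benzoate could only be cleaved late by hydroxide or halide, which the acyloxy ketal and the ketone would not tolerate.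

8 to 6: the C=N2 bond is cut (diazo transfer to a methyl ketone). This removes the sensitive diazo group from all earlier steps. The forward step must enolise the methyl group in the presence of a doubly activated CH2 and an electrophilic enoate, hence a hindered amide base at −78 °C.

6 to 3 and 5: the C=C bond is cut (phosphonate olefination). It joins a C10 ketophosphonate to a two-carbon aldehyde ester and sets the alkene geometry. No excess base may remain once the skipped enyne has formed.

3 to 1 and 2: the C–C bond between the phosphonate α-carbon and the propargylic CH2 is cut, giving two commercial materials. The forward step must stop at monoalkylation.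

5 to 4: the aldehyde is traced to the central C–C bond of a tartrate diester. One purchasable diester gives two equivalents of the glyoxylate. The demand is only that the aldehyde is used fresh.

11 to 9: the triple bond is traced to two eliminations from a chloro acetal. The product boils near room temperature and must be distilled cold into the reaction solvent.

21 to 18 and 19: the CH2–C(spiro) bond and the lactone O–C(=O) bond are cut. Both rings of the spiroketal lactone fall away to a toluate and a six-carbon chiral lactone. The forward step needs a benzylic anion that adds to an enolisable lactone faster than it is quenched, and acid to equilibrate the spiro centre.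

18 to 17 to 16: the C–Br bond and the two O–benzyl bonds are cut, back to a commercial orsellinate. Bromination must take the position para to one ether oxygen and not the position between the two.

## Other disconnections considered

Alternative 1: The cut runs through the depside ester C–O bond and the ring A C–C bond between the ester-bearing carbon and the carbon carrying the side chain, so ring A unravels to a chain of alternating carbonyls.
- Forward step: dioxinone A1 would be heated with the ring B bromophenol A2. Acetone would be lost, the phenol would add to the acylketene, and Cs2CO3 followed by acid would fold the chain by aldol condensation and dehydration to depside A3.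
- In its favour: the hindered aryl ester would form under neutral heat without activating a 2,6-disubstituted benzoic acid. The ester link and ring A would arise in one operation, the ketone travels as a dioxolane, and the ether bridge would then close intramolecularly from the bromide.
- Against it here: A1 is a long enolisable chain costing several acylations. The ortho-brominated phenol A2 is a weak partner for the ketene. Ring A arrives as a free resorcinol, so the methoxy group needs a later selective methylation. The depside ester must survive a basic copper step where acyl transfer and Smiles-type migration threaten.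
- Comparison: both plans build ring A de novo, and the alternative forms one more strategic bond in its key step. Its intramolecular ether closure is the better answer to the hindered ether than the intermolecular coupling of step 10. The chosen plan fixes the hydroxyl/methoxy relation by the polarity of a pericyclic cascade, where the alternative depends on one aldol mode among several, and it delivers the two oxygens already differentiated. The step counts should be about equal.

Alternative 2: The cut removes the CH2–C(spiro) bond and the lactone O–C(=O) bond of the ring B isochromanone.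
- Forward step: the benzylic anion of 17 (LiN(iPr)2, −78 °C) would add to lactone 19, the hemiketal alkoxide would close onto the methyl ester, and acid would equilibrate the spiro centre to give A4.
- In its favour: two bonds and both rings of the spiroketal lactone in one convergent operation, stereochemistry from a cheap lactone, and a thermodynamically set spiro centre.
- Against it here: as the step that carries the strategy it deals only with ring B and leaves the ring A pattern and the seven-membered ring to other chemistry. A4 has no handle at C5, so halogenation would follow on the more valuable spiroketal and must tell C5 from C7. The enolisable lactone can quench the anion.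
- Comparison: for ring B the two plans are equal, since step 9 uses the same polarity on the already brominated ester 18. Applied to ring A as well (acylating a 4-O-methylorsellinate anion with a hexanoic acid derivative), this logic would reach an oxoheptyl salicylate in two or three steps against the six of steps 1 to 6, so on step economy the alternative is the better. Its price is strong-base carbanion chemistry and an enolisable ketone present before the ether coupling, where the alkyne of the chosen plan is inert.

Alternative 3: The cut removes the aryl–CH2 and aryl–C(=O) bonds on neighbouring ring B carbons.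
- Forward step: the aryne released from silyl triflate A5 by CsF would insert into a C–C bond of dimethyl malonate A6 to give homophthalate A7.
- In its favour: both carbon substituents are placed in one step with regiochemistry set by the alkoxy group beside the aryne, under near-neutral fluoride conditions, and the two esters of A7 differ in reactivity.
- Against it here: no ring closes and no stereocentre is set. A5 needs several steps. The acetate arm of A7 must still be turned into the hydroxy ketone chain and the spiroketal, four or more steps where step 9 needs one. The C5 halogen is still missing.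
- Comparison: on regiocontrol of the ring B carbon substituents the alternative is the equal of the chosen plan, which buys that pattern in 16. On mildness of the bond-forming step it is the better. On step economy and convergence it is weaker, and like Alternative 2 it leaves ring A and the central ring untouched.

Key step: step 6

Assumption: (R)-6-methyloxan-2-one (19) is bought as the single enantiomer, and the spiro centre of the target is taken as the thermodynamically preferred epimer, so that acid equilibration sets it.

## Route

Step 1
Reactants: 1 diethyl (2-oxopropyl)phosphonate; 2 1-bromohept-2-yne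
Product: 3 diethyl (2-oxodec-5-yn-3-yl)phosphonate (racemic)
Conditions: NaH, THF, 0 °C; then 2, 0 °C → rt
Reagents that add atoms: none
Why: The sodium salt of the β-ketophosphonate is alkylated at carbon by the reactive propargylic bromide (SN2 alkylation of a stabilised carbanion); a slight excess of 1 limits dialkylation, and the new stereocentre disappears in step 3.

Step 2
Reactants: 4 dibenzyl (2R,3R)-tartrate
Product: 5 benzyl glyoxylate
Conditions: H5IO6, Et2O, rt
Reagents that add atoms: none
Why: Periodate glycol cleavage (Malaprade oxidation) of the tartrate diester gives two molecules of the aldehyde ester; the benzyl group enters here so that the ring A carboxyl can later be freed by hydrogenolysis.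

Step 3
Reactants: 3 diethyl (2-oxodec-5-yn-3-yl)phosphonate; 5 benzyl glyoxylate
Product: 6 benzyl (E)-3-acetyldec-2-en-5-ynoate
Conditions: NaH (1.0 equiv), THF, 0 °C; then 5, −78 → 0 °C
Reagents that add atoms: none
Why: Horner–Wadsworth–Emmons olefination of a very electrophilic aldehyde; the stabilised anion should give mainly the alkene with acyl and ester trans (E), also the less strained isomer, and using exactly one equivalent of base leaves none to isomerise the acidic skipped CH2.

Step 4
Reactants: 6 benzyl (E)-3-acetyldec-2-en-5-ynoate
Product: 8 benzyl (E)-3-(2-diazoacetyl)dec-2-en-5-ynoate, via trifluoroacetyl diketone 7 (not isolated)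
Conditions: LiN(SiMe3)2, THF, −78 °C; CF3CO2CH2CF3; aq HCl; then MsN3, Et3N, H2O, MeCN, rt
Reagents that add atoms: methanesulfonyl azide, CS(=O)(=O)N=[N+]=[N-]
Why: Detrifluoroacetylative diazo transfer: the kinetic methyl enolate is trifluoroacetylated to 7, and the activated diketone accepts N2 from the sulfonyl azide with loss of the trifluoroacetyl group. Slow addition of 6 to the hindered base at −78 °C favours the methyl group over the CH2 and over conjugate addition.

Step 5
Reactants: 9 2-chloro-1,1-dimethoxyethane
Product: 11 methoxyethyne, via sodium methoxyethynide 10 (not isolated)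
Conditions: NaNH2 (3 equiv), liq NH3, −33 °C; then aq NH4Cl, −70 °C; distil into cold ClCH2CH2Cl
Reagents that add atoms: none
Why: Two successive eliminations (methanol, then HCl) by amide base give the ynol ether, held as its sodium acetylide 10 until cold protonation; this is the standard preparation of alkoxyethynes from chloroacetaldehyde acetals.

Step 6
Reactants: 8 benzyl (E)-3-(2-diazoacetyl)dec-2-en-5-ynoate; 11 methoxyethyne
Product: 15 benzyl 2-(hept-2-yn-1-yl)-6-hydroxy-4-methoxybenzoate, via vinylketene 12 (not isolated), via vinylcyclobutenone 13 (not isolated), via dienylketene 14 (not isolated)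
Conditions: hν (Pyrex-filtered medium-pressure Hg lamp, λ > 300 nm), 11 (4 equiv), ClCH2CH2Cl, 5 °C; then N2 purge, 80 °C
Reagents that add atoms: none
Why: Light expels N2 from 8 and the vinyl group migrates (photochemical Wolff rearrangement) to give vinylketene 12. The CH carbon of 11, the nucleophilic end of the ynol ether, bonds to the ketene carbonyl carbon and the oxygen-bearing carbon to the ketene α-carbon in a regiospecific [2+2] cycloaddition that closes the four-membered ring of 13. At 80 °C 13 opens by four-electron electrocyclic cleavage to dienylketene 14, and the six-membered ring closes by six-electron disrotatory electrocyclisation between the ketene carbon and the ester-bearing vinyl carbon, followed by tautomerisation to phenol 15. The closest known reaction type is the photochemical Wolff variant of the Danheiser benzannulation of α-diazo enones with alkoxyalkynes. No stereocentre survives, since the only sp3 ring carbon of 13 is racemic and becomes aromatic. The selectivity needed is regiochemical and rests on the polarity of ketene and ynol ether, which puts methoxy meta to the new hydroxyl with a ring CH between them. The E enoate keeps the ester on the outside of the triene, so the carbon–carbon closure is unhindered and the ester carbonyl cannot reach the ketene to close a pyranone. The isolated internal alkyne is too weakly activated to compete with the ynol ether, excess 11 is purged before heating, and light above 300 nm spares the benzyl ester.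

Step 7
Reactants: 16 methyl 2,4-dihydroxy-6-methylbenzoate
Product: 17 methyl 2,4-bis(benzyloxy)-6-methylbenzoate
Conditions: BnBr, K2CO3, DMF, 60 °C
Reagents that add atoms: benzyl bromide, BrCc1ccccc1
Why: Williamson etherification of both phenols; warming in DMF is needed for the hydroxyl that is hydrogen-bonded to the ester.

Step 8
Reactants: 17 methyl 2,4-bis(benzyloxy)-6-methylbenzoate
Product: 18 methyl 4,6-bis(benzyloxy)-3-bromo-2-methylbenzoate
Conditions: NBS, MeCN, 0 °C → rt
Reagents that add atoms: N-bromosuccinimide, O=C1CCC(=O)N1Br
Why: Electrophilic aromatic bromination under ionic conditions; the position para to one benzyloxy group and ortho to the other should react in preference to the position squeezed between the two ethers, as is usual for 1,3-dialkoxyarenes.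

Step 9
Reactants: 18 methyl 4,6-bis(benzyloxy)-3-bromo-2-methylbenzoate; 19 (R)-6-methyloxan-2-one
Product: 21 (3S,6'R)-6,8-bis(benzyloxy)-5-bromo-6'-methylspiro[isochromane-3,2'-oxan]-1-one, via hydroxy keto ester 20 (not isolated)
Conditions: LiN(iPr)2 (2.2 equiv), THF, −78 °C; then 19, −78 → 0 °C; aq HCl; then TsOH·H2O (cat.), toluene, 60 °C
Reagents that add atoms: none
Why: Lateral lithiation of the ortho-toluate and addition of the benzylic anion to the lactone carbonyl give, after protonation, hydroxy keto ester 20 in equilibrium with its cyclic hemiketal; acid then closes the lactone onto the methyl ester with loss of methanol. The carbinol centre comes unchanged from 19 (R), and the spiro centre is set under equilibrating acid as the epimer with the lactone oxygen axial and both carbon substituents of the oxane equatorial (S). The second equivalent of base covers the acidic ketone that forms.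

Step 10
Reactants: 15 benzyl 2-(hept-2-yn-1-yl)-6-hydroxy-4-methoxybenzoate; 21 (3S,6'R)-6,8-bis(benzyloxy)-5-bromo-6'-methylspiro[isochromane-3,2'-oxan]-1-one
Product: 22 benzyl 2-{[(3S,6'R)-6,8-bis(benzyloxy)-6'-methyl-1-oxospiro[isochromane-3,2'-oxan]-5-yl]oxy}-6-(hept-2-yn-1-yl)-4-methoxybenzoate
Conditions: CuI (20 mol %), picolinic acid (40 mol %), K3PO4, DMSO, 90 °C
Reagents that add atoms: none
Why: Copper-catalysed Ullmann-type diaryl ether synthesis: the phenoxide of 15 replaces bromide at the only halogenated carbon of 21, with the picolinic acid ligand system that was developed for ortho-substituted partners. The internal alkyne, the benzyl ester and the benzyl ethers offer no site that phosphate base should attack.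

Step 11
Reactants: 22 benzyl 2-{[(3S,6'R)-6,8-bis(benzyloxy)-6'-methyl-1-oxospiro[isochromane-3,2'-oxan]-5-yl]oxy}-6-(hept-2-yn-1-yl)-4-methoxybenzoate
Product: 23 benzyl 2-{[(3S,6'R)-6,8-bis(benzyloxy)-6'-methyl-1-oxospiro[isochromane-3,2'-oxan]-5-yl]oxy}-4-methoxy-6-(2-oxoheptyl)benzoate
Conditions: Ph3PAuNTf2 (5 mol %), H2O (10 equiv), 1,4-dioxane, 40 °C
Reagents that add atoms: water, O
Why: Gold-catalysed alkyne hydration with neighbouring-carbonyl participation: the benzyl ester carbonyl oxygen adds to the activated alkyne at the carbon next to the benzylic CH2 through a six-membered ring (6-exo-dig), and water opens the cyclic oxocarbenium ion at the former carbonyl carbon, restoring the ester and leaving the ketone on that carbon. Without the ester the two alkyne carbons would be indistinguishable; the seven-membered mode is disfavoured.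

Step 12
Reactants: 23 benzyl 2-{[(3S,6'R)-6,8-bis(benzyloxy)-6'-methyl-1-oxospiro[isochromane-3,2'-oxan]-5-yl]oxy}-4-methoxy-6-(2-oxoheptyl)benzoate
Product: 24 2-{[(3S,6'R)-6,8-dihydroxy-6'-methyl-1-oxospiro[isochromane-3,2'-oxan]-5-yl]oxy}-4-methoxy-6-(2-oxoheptyl)benzoic acid
Conditions: H2 (1 atm), Pd/C, EtOAc, rt
Reagents that add atoms: none
Why: Hydrogenolysis of the three O-benzyl groups (one ester, two ethers) over palladium; the dialkyl ketone, the diaryl ether, the aryl methyl ether and the acyloxy ketal should not be reduced at one atmosphere.

Step 13
Reactants: 24 2-{[(3S,6'R)-6,8-dihydroxy-6'-methyl-1-oxospiro[isochromane-3,2'-oxan]-5-yl]oxy}-4-methoxy-6-(2-oxoheptyl)benzoic acid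
Product: 25 target depsidone CNP0301127.1 (spiro carbon S, methyl-bearing carbon R)
Conditions: DCC, pyridine, CH2Cl2 (2 mM), 0 °C → rt
Reagents that add atoms: none
Why: Carbodiimide lactonisation of a 2-aryloxybenzoic acid onto the ortho hydroxyl of the other ring, the usual closure of the depsidone seven-membered ring. Only the hydroxyl beside the ether bridge can reach the activated carboxyl; the other is para to the bridge and hydrogen-bonded to the lactone carbonyl. High dilution and the absence of strong base should limit oligomerisation and enolisation of the side-chain ketone.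

## Compound list

1 | diethyl (2-oxopropyl)phosphonate | CCOP(=O)(CC(C)=O)OCC | starting material
2 | 1-bromohept-2-yne | CCCCC#CCBr | starting material
3 | diethyl (2-oxodec-5-yn-3-yl)phosphonate (racemic) | CCCCC#CCC(C(C)=O)P(=O)(OCC)OCC | intermediate
4 | dibenzyl (2R,3R)-tartrate | O=C(OCc1ccccc1)[C@H](O)[C@@H](O)C(=O)OCc1ccccc1 | starting material
5 | benzyl glyoxylate | O=CC(=O)OCc1ccccc1 | intermediate
6 | benzyl (E)-3-acetyldec-2-en-5-ynoate | CC(=O)/C(CC#CCCCC)=C/C(=O)OCc1ccccc1 | intermediate
7 | benzyl (E)-3-(4,4,4-trifluoro-3-oxobutanoyl)dec-2-en-5-ynoate | O=C(CC(=O)C(F)(F)F)/C(CC#CCCCC)=C/C(=O)OCc1ccccc1 | intermediate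
8 | benzyl (E)-3-(2-diazoacetyl)dec-2-en-5-ynoate | [N-]=[N+]=CC(=O)/C(CC#CCCCC)=C/C(=O)OCc1ccccc1 | intermediate
9 | 2-chloro-1,1-dimethoxyethane | COC(CCl)OC | starting material
10 | sodium methoxyethynide | [Na+].[C-]#COC | intermediate
11 | methoxyethyne | COC#C | intermediate
12 | benzyl (E)-3-(2-oxoethenyl)dec-2-en-5-ynoate (vinylketene) | O=C=C/C(CC#CCCCC)=C/C(=O)OCc1ccccc1 | intermediate
13 | benzyl (E)-3-(2-methoxy-4-oxocyclobut-2-en-1-yl)dec-2-en-5-ynoate (racemic) | COC1=CC(=O)C1/C(CC#CCCCC)=C/C(=O)OCc1ccccc1 | intermediate
14 | benzyl (2E,4E)-3-(hept-2-yn-1-yl)-5-methoxy-7-oxohepta-2,4,6-trienoate (dienylketene) | O=C=C/C(OC)=C\C(CC#CCCCC)=C\C(=O)OCc1ccccc1 | intermediate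
15 | benzyl 2-(hept-2-yn-1-yl)-6-hydroxy-4-methoxybenzoate | O=C(OCc1ccccc1)c1c(O)cc(OC)cc1CC#CCCCC | intermediate
16 | methyl 2,4-dihydroxy-6-methylbenzoate | COC(=O)c1c(C)cc(O)cc1O | starting material
17 | methyl 2,4-bis(benzyloxy)-6-methylbenzoate | COC(=O)c1c(C)cc(OCc2ccccc2)cc1OCc1ccccc1 | intermediate
18 | methyl 4,6-bis(benzyloxy)-3-bromo-2-methylbenzoate | COC(=O)c1c(C)c(Br)c(OCc2ccccc2)cc1OCc1ccccc1 | intermediate
19 | (R)-6-methyloxan-2-one | O=C1CCC[C@@H](C)O1 | starting material
20 | methyl 4,6-bis(benzyloxy)-3-bromo-2-[(6R)-6-hydroxy-2-oxoheptyl]benzoate | COC(=O)c1c(CC(=O)CCC[C@@H](C)O)c(Br)c(OCc2ccccc2)cc1OCc1ccccc1 | intermediate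
21 | (3S,6'R)-6,8-bis(benzyloxy)-5-bromo-6'-methylspiro[isochromane-3,2'-oxan]-1-one | c1ccccc1COc1cc(OCc2ccccc2)c2c(c1Br)C[C@]1(CCC[C@@H](C)O1)OC2=O | intermediate
22 | benzyl 2-{[(3S,6'R)-6,8-bis(benzyloxy)-6'-methyl-1-oxospiro[isochromane-3,2'-oxan]-5-yl]oxy}-6-(hept-2-yn-1-yl)-4-methoxybenzoate | CCCCC#CCc1cc(OC)cc(Oc2c(OCc3ccccc3)cc(OCc3ccccc3)c3c2C[C@]2(CCC[C@@H](C)O2)OC3=O)c1C(=O)OCc1ccccc1 | intermediate
23 | benzyl 2-{[(3S,6'R)-6,8-bis(benzyloxy)-6'-methyl-1-oxospiro[isochromane-3,2'-oxan]-5-yl]oxy}-4-methoxy-6-(2-oxoheptyl)benzoate | CCCCCC(=O)Cc1cc(OC)cc(Oc2c(OCc3ccccc3)cc(OCc3ccccc3)c3c2C[C@]2(CCC[C@@H](C)O2)OC3=O)c1C(=O)OCc1ccccc1 | intermediate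
24 | 2-{[(3S,6'R)-6,8-dihydroxy-6'-methyl-1-oxospiro[isochromane-3,2'-oxan]-5-yl]oxy}-4-methoxy-6-(2-oxoheptyl)benzoic acid | CCCCCC(=O)Cc1cc(OC)cc(Oc2c(O)cc(O)c3c2C[C@]2(CCC[C@@H](C)O2)OC3=O)c1C(=O)O | intermediate
25 | CNP0301127.1: depsidone in which ring A (methoxy, 2-oxoheptyl) and ring B (free hydroxyl) are bridged by ester and ether, ring B fused to the (3S)-spiro[isochromane-3,2'-oxan]-1-one with (6'R)-methyl | CCCCCC(=O)Cc1cc(OC)cc2c1C(=O)Oc1cc(O)c3c(c1O2)C[C@]1(CCC[C@@H](C)O1)OC3=O | target

## Step count and least certain steps

Total step count: 13. Longest linear sequence: 8 steps (1, 3, 4, 6, 10, 11, 12, 13); the ring B branch (7, 8, 9) joins at step 10.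

Step 6 (key step). What is most likely to go wrong is that capture of vinylketene 12 by the ynol ether loses to decay of the ketene. The decay paths are E to Z photoisomerisation of the enoate followed by closure of the ester carbonyl onto the ketene, and ketene dimerisation. The cause is that 11 is dilute, low-boiling and itself sensitive to light and heat. The fallback leaves photochemistry aside and builds the same ring by a thermal [4+2] cycloaddition. It sets out from 2: copper-mediated coupling with benzyl propiolate (CuI, NaI, K2CO3, DMF, rt) should give benzyl deca-2,5-diynoate F1. Heating F1 with (E)-1,3-dimethoxy-1-(trimethylsilyloxy)buta-1,3-diene in toluene should give the cycloadduct benzyl 2-(hept-2-yn-1-yl)-4,6-dimethoxy-6-(trimethylsilyloxy)cyclohexa-1,4-diene-1-carboxylate F2, the nucleophilic diene terminus bonding to the β-carbon of the ynoate. Dilute acid then removes methanol and the silyl group, and the fallback comes back to the route at 15.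

Step 10. What is most likely to go wrong is stalling of the coupling, with protodebromination of 21 and slow base-induced propargyl-to-allene isomerisation of 15 taking over at 90 °C. The cause is a bromide flanked by a benzyloxy group and the ring CH2 and deactivated by two alkoxy donors, facing a chelated, electron-poor phenoxide. The fallback is a metal-free arylation through a diaryliodonium salt, and sets out from 17. Iodination (N-iodosuccinimide, catalytic CF3CO2H, MeCN) in place of step 8 should give methyl 4,6-bis(benzyloxy)-3-iodo-2-methylbenzoate F3. The annulation of step 9 with 19 should give (3S,6'R)-6,8-bis(benzyloxy)-5-iodo-6'-methylspiro[isochromane-3,2'-oxan]-1-one F4. Oxidation to trivalent iodine (mCPBA, TsOH·H2O, MeCN) and capture by 1,3,5-trimethoxybenzene should give [(3S,6'R)-6,8-bis(benzyloxy)-6'-methyl-1-oxospiro[isochromane-3,2'-oxan]-5-yl](2,4,6-trimethoxyphenyl)iodonium tosylate F5. F5 and 15 with K2CO3 in toluene at 50 °C should transfer the ring B aryl group to the phenoxide oxygen by ligand coupling, which is little affected by ortho substituents, and the fallback returns to the route at 22.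

Step 13. What is most likely to go wrong is diversion of the activated carboxyl to the side-chain ketone (enol lactonisation to a 3-pentylisocoumarin). The ketone oxygen is six atoms from the carboxyl carbon, whereas the phenol must close a seven-membered ring. The fallback carries the ketone through the ring closure as a dioxolane, and sets out from 23. 1,2-Bis(trimethylsilyloxy)ethane with catalytic TMSOTf (CH2Cl2, −78 °C) should give benzyl 2-{[(3S,6'R)-6,8-bis(benzyloxy)-6'-methyl-1-oxospiro[isochromane-3,2'-oxan]-5-yl]oxy}-4-methoxy-6-[(2-pentyl-1,3-dioxolan-2-yl)methyl]benzoate F6. Hydrogenolysis as in step 12 should give the dihydroxy acid 2-{[(3S,6'R)-6,8-dihydroxy-6'-methyl-1-oxospiro[isochromane-3,2'-oxan]-5-yl]oxy}-4-methoxy-6-[(2-pentyl-1,3-dioxolan-2-yl)methyl]benzoic acid F7. DCC closure as in step 13, now with no competing carbonyl, should give the ethylene ketal of the target depsidone F8. Pyridinium p-toluenesulfonate in wet acetone should release the ketone, and the fallback arrives at 25.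

Step 4. What is most likely to go wrong is deprotonation at the CH2 between alkene and alkyne, or conjugate addition to the electron-poor enoate, in place of clean enolisation of the methyl ketone; either leads to isomerisation and oligomers. The cause is that this CH2 is vinylogous to the ester and propargylic, so its acidity is close to that of the methyl group. The fallback makes the diazo ketone by acylating a diazomethane equivalent, with no strong base on the enoate, and sets out from 2 and 5. tert-Butyl diethylphosphonoacetate is alkylated with 2 (NaH, THF) to tert-butyl 2-(diethoxyphosphoryl)non-4-ynoate F9. Olefination of 5 should give 4-benzyl 1-tert-butyl (E)-2-(hept-2-yn-1-yl)but-2-enedioate F10. CF3CO2H should remove the tert-butyl group to give (E)-4-(benzyloxy)-2-(hept-2-yn-1-yl)-4-oxobut-2-enoic acid F11. Oxalyl chloride should give benzyl (E)-3-(chlorocarbonyl)dec-2-en-5-ynoate F12, which with trimethylsilyldiazomethane (MeCN/THF, 0 °C) should give the diazo ketone, and the fallback rejoins the route at 8.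

## Further compounds

F1 | step 6 | benzyl deca-2,5-diynoate | CCCCC#CCC#CC(=O)OCc1ccccc1
F2 | step 6 | benzyl 2-(hept-2-yn-1-yl)-4,6-dimethoxy-6-(trimethylsilyloxy)cyclohexa-1,4-diene-1-carboxylate (racemic) | COC1=CC(OC)(O[Si](C)(C)C)C(C(=O)OCc2ccccc2)=C(CC#CCCCC)C1
F3 | step 10 | methyl 4,6-bis(benzyloxy)-3-iodo-2-methylbenzoate | COC(=O)c1c(C)c(I)c(OCc2ccccc2)cc1OCc1ccccc1
F4 | step 10 | (3S,6'R)-6,8-bis(benzyloxy)-5-iodo-6'-methylspiro[isochromane-3,2'-oxan]-1-one | c1ccccc1COc1cc(OCc2ccccc2)c2c(c1I)C[C@]1(CCC[C@@H](C)O1)OC2=O
F5 | step 10 | [(3S,6'R)-6,8-bis(benzyloxy)-6'-methyl-1-oxospiro[isochromane-3,2'-oxan]-5-yl](2,4,6-trimethoxyphenyl)iodonium 4-methylbenzenesulfonate | COc1cc(OC)c([I+]c2c(OCc3ccccc3)cc(OCc3ccccc3)c3c2C[C@]2(CCC[C@@H](C)O2)OC3=O)c(OC)c1.Cc1ccc(cc1)S(=O)(=O)[O-]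
F6 | step 13 | benzyl 2-{[(3S,6'R)-6,8-bis(benzyloxy)-6'-methyl-1-oxospiro[isochromane-3,2'-oxan]-5-yl]oxy}-4-methoxy-6-[(2-pentyl-1,3-dioxolan-2-yl)methyl]benzoate | CCCCCC1(Cc2cc(OC)cc(Oc3c(OCc4ccccc4)cc(OCc4ccccc4)c4c3C[C@]3(CCC[C@@H](C)O3)OC4=O)c2C(=O)OCc2ccccc2)OCCO1
F7 | step 13 | 2-{[(3S,6'R)-6,8-dihydroxy-6'-methyl-1-oxospiro[isochromane-3,2'-oxan]-5-yl]oxy}-4-methoxy-6-[(2-pentyl-1,3-dioxolan-2-yl)methyl]benzoic acid | CCCCCC1(Cc2cc(OC)cc(Oc3c(O)cc(O)c4c3C[C@]3(CCC[C@@H](C)O3)OC4=O)c2C(=O)O)OCCO1
F8 | step 13 | ethylene ketal of the target depsidone at the side-chain ketone | CCCCCC1(Cc2cc(OC)cc3c2C(=O)Oc2cc(O)c4c(c2O3)C[C@]2(CCC[C@@H](C)O2)OC4=O)OCCO1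
F9 | step 4 | tert-butyl 2-(diethoxyphosphoryl)non-4-ynoate (racemic) | CCCCC#CCC(C(=O)OC(C)(C)C)P(=O)(OCC)OCC
F10 | step 4 | 4-benzyl 1-tert-butyl (E)-2-(hept-2-yn-1-yl)but-2-enedioate | CC(C)(C)OC(=O)/C(CC#CCCCC)=C/C(=O)OCc1ccccc1
F11 | step 4 | (E)-4-(benzyloxy)-2-(hept-2-yn-1-yl)-4-oxobut-2-enoic acid | OC(=O)/C(CC#CCCCC)=C/C(=O)OCc1ccccc1
F12 | step 4 | benzyl (E)-3-(chlorocarbonyl)dec-2-en-5-ynoate | ClC(=O)/C(CC#CCCCC)=C/C(=O)OCc1ccccc1
A1 | alternative 1 | 2,2-dimethyl-6-[2,4-dioxo-5-(2-pentyl-1,3-dioxolan-2-yl)pentyl]-4H-1,3-dioxin-4-one | CCCCCC1(CC(=O)CC(=O)CC2=CC(=O)OC(C)(C)O2)OCCO1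
A2 | alternative 1 | (3S,6'R)-8-(benzyloxy)-5-bromo-6-hydroxy-6'-methylspiro[isochromane-3,2'-oxan]-1-one | Oc1cc(OCc2ccccc2)c2c(c1Br)C[C@]1(CCC[C@@H](C)O1)OC2=O
A3 | alternative 1 | (3S,6'R)-8-(benzyloxy)-5-bromo-6'-methyl-1-oxospiro[isochromane-3,2'-oxan]-6-yl 2,4-dihydroxy-6-[(2-pentyl-1,3-dioxolan-2-yl)methyl]benzoate | CCCCCC1(Cc2cc(O)cc(O)c2C(=O)Oc2cc(OCc3ccccc3)c3c(c2Br)C[C@]2(CCC[C@@H](C)O2)OC3=O)OCCO1
A4 | alternative 2 | (3S,6'R)-6,8-bis(benzyloxy)-6'-methylspiro[isochromane-3,2'-oxan]-1-one | c1ccccc1COc1cc(OCc2ccccc2)c2c(c1)C[C@]1(CCC[C@@H](C)O1)OC2=O
A5 | alternative 3 | 3,5-bis(benzyloxy)-2-(trimethylsilyl)phenyl trifluoromethanesulfonate | C[Si](C)(C)c1c(OCc2ccccc2)cc(OCc2ccccc2)cc1OS(=O)(=O)C(F)(F)F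
A6 | alternative 3 | dimethyl malonate | COC(=O)CC(=O)OC
A7 | alternative 3 | methyl 2,4-bis(benzyloxy)-6-(2-methoxy-2-oxoethyl)benzoate | COC(=O)Cc1cc(OCc2ccccc2)cc(OCc2ccccc2)c1C(=O)OC
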